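**Strategy.** The synthesis rests on disconnecting ring C, the right-hand dihydropyran (O1, C2, C3, C4), at C2–C3. C2 is an allylic ether carbon: it carries O1 and the first alkene of the diene, the retron of an SN2′ allylic alkylation, while the C3–C4 ethylene bridge can come from hydroboration of an aryl vinyl group. In one pot the key step converts an achiral 2-vinylaryl (Z)-3-chloroallyl ether into the (R)-2-vinylchroman by hydroboration and copper-catalysed enantioselective ring-closing allyl–alkyl coupling. Both benzenoid chromans are then ring-expanded to tropolone methyl ethers, joined by Suzuki coupling and demethylated.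

Key step: step 5

Remark: the target is drawn as one tropolone tautomer; the 7-oxo-8-hydroxy and 8-oxo-7-hydroxy forms interconvert, so the O-methyl regioisomer formed in the ring expansion leads to the target after demethylation, and compounds 1, 3 and 14 are taken as catalogue materials.

Locants: each half is numbered as a chroman (O1, C2, C3, C4, C4a, C5–C8, C8a) and, after ring expansion, as a cyclohepta[b]pyran (O1, C2–C4, C4a, C5–C9, C9a). Rings A/B are the left tropolone/dihydropyran, rings C/D the right dihydropyran/tropolone. The target is (2R,3R) in ring B and (2R) in ring C.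

**Step 1**
Reactants: 1 2,4-dihydroxy-5-methoxybenzaldehyde
Product: 2 2-hydroxy-5-methoxy-4-(methoxymethoxy)benzaldehyde
Conditions: MOMCl (1.05 equiv), i-Pr2NEt, CH2Cl2, 0 °C
Reagents that add atoms: chloromethyl methyl ether, COCCl
Why: Williamson-type O-alkylation; the 4-OH (para to CHO, more acidic, not hydrogen-bonded) should react in preference to the chelated 2-OH.

**Step 2**
Reactants: 2 2-hydroxy-5-methoxy-4-(methoxymethoxy)benzaldehyde; 3 (Z)-3-iodoprop-2-en-1-ol
Product: 4 2-{[(1Z)-3-hydroxyprop-1-en-1-yl]oxy}-5-methoxy-4-(methoxymethoxy)benzaldehyde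
Conditions: CuI (10 mol %), N,N-dimethylglycine·HCl (20 mol %), Cs2CO3, 1,4-dioxane, 70 °C
Reagents that add atoms: none
Why: Ullmann-type copper-catalysed O-vinylation of a phenol with a vinyl iodide, which proceeds with retention of alkene geometry; the phenoxide should couple in preference to the aliphatic hydroxyl.

**Step 3**
Reactants: 4 2-{[(1Z)-3-hydroxyprop-1-en-1-yl]oxy}-5-methoxy-4-(methoxymethoxy)benzaldehyde
Product: 5 (2Z)-3-[2-ethenyl-4-methoxy-5-(methoxymethoxy)phenoxy]prop-2-en-1-ol
Conditions: Ph3PCH3Br (2.5 equiv), KOtBu (2.4 equiv), THF, 0 to 25 °C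
Reagents that add atoms: methyltriphenylphosphonium bromide, C[P+](c1ccccc1)(c1ccccc1)c1ccccc1.[Br-]
Why: Wittig methylenation of the aryl aldehyde; one further equivalent of ylide is consumed as base by the allylic hydroxyl, and the Z-enol ether is inert to the ylide.

**Step 4**
Reactants: 5 (2Z)-3-[2-ethenyl-4-methoxy-5-(methoxymethoxy)phenoxy]prop-2-en-1-ol
Product: 6 1-{[(1Z)-3-chloroprop-1-en-1-yl]oxy}-2-ethenyl-4-methoxy-5-(methoxymethoxy)benzene
Conditions: PPh3, hexachloroacetone, 2,6-lutidine (cat.), CH2Cl2, 0 °C; used at once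
Reagents that add atoms: hexachloroacetone, ClC(Cl)(Cl)C(=O)C(Cl)(Cl)Cl
Why: Appel-type chlorination (chlorophosphonium from PPh3 and hexachloroacetone, SN2 at the primary carbon) under neutral conditions, which is known to convert allylic alcohols into chlorides without allylic transposition or change of alkene geometry.

**Step 5**
Reactants: 6 1-{[(1Z)-3-chloroprop-1-en-1-yl]oxy}-2-ethenyl-4-methoxy-5-(methoxymethoxy)benzene
Product: 8 (2R)-2-ethenyl-6-methoxy-7-(methoxymethoxy)-3,4-dihydro-2H-chromene, via B-alkyl-9-BBN borane 7 (not isolated)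
Conditions: 9-BBN dimer (0.52 equiv), THF, 25 °C; then KOEt (1.2 equiv), CuOTf·0.5C7H8 (10 mol %), (R)-DTBM-SEGPHOS (11 mol %), 1,4-dioxane, 15 °C
Reagents that add atoms: none
Why: Proposed new method: 9-BBN adds anti-Markovnikov to the aryl vinyl group (it is selective for the terminal alkene over the 1,2-disubstituted enol ether), ethoxide turns borane 7 into a borate that transfers the C3 alkyl group to copper, and the alkylcopper attacks C2 of the γ-aryloxyallyl chloride in an anti-SN2′ oxidative addition, after which reductive elimination from the σ-allyl copper intermediate (trivalent copper) forms C2–C3 and leaves the vinyl group on C2. The closest known reaction types are the intermolecular copper/DTBM-SEGPHOS-catalysed enantioselective γ-selective coupling of alkyl-9-BBN reagents with (Z)-allylic chlorides and the copper-catalysed SN2′ alkylation of γ-acyloxyallyl halides; neither has been run as a ring closure or with a γ-aryloxy group. Ring C closes in a 6-exo-trig SN2′ mode, the allylic C=C staying outside the ring. The C2 stereocentre is set by the chiral bisphosphine on copper, which selects one enantiotopic face of the Z-alkene; the (R)-sense is assigned by analogy, and the ligand antipode is the remedy if the sense proves opposite. The step needs γ- over α-attack, which ring size secures (six- against eight-membered), and formation of the borate before the alkoxide can meet the allylic chloride, which the order of addition secures.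

**Step 6**
Reactants: 8 (2R)-2-ethenyl-6-methoxy-7-(methoxymethoxy)-3,4-dihydro-2H-chromene
Product: 10 (2R)-2-ethenyl-6,6-dimethoxy-3,4-dihydro-2H-chromen-7(6H)-one, via free phenol 9 (not isolated)
Conditions: HCl (cat.), MeOH, 40 °C; then NaHCO3, PhI(OAc)2 (1.1 equiv), MeOH, 0 °C
Reagents that add atoms: methanol, CO
Why: acid-catalysed acetal exchange frees the phenol, and hypervalent-iodine oxidative dearomatisation of the 2-methoxyphenol in methanol gives the o-quinone monoketal by attack of methanol at the methoxy-bearing ortho carbon; the β-alkoxy dienone should not dimerise.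

**Step 7**
Reactants: 10 (2R)-2-ethenyl-6,6-dimethoxy-3,4-dihydro-2H-chromen-7(6H)-one
Product: 11 σ-homo-o-quinone monoketal, i.e. 10 with a CH(CH3) bridge across C4a–C5 (methylcyclopropane, mixture at the three new centres)
Conditions: [PhS(O)(NMe2)Et]BF4 (1.5 equiv), NaH, DMSO, 25 °C
Reagents that add atoms: (dimethylamino)ethylphenyloxosulfonium tetrafluoroborate, CC[S+](=O)(N(C)C)c1ccccc1.F[B-](F)(F)F
Why: Corey–Chaykovsky-type nucleophilic cyclopropanation with Johnson's ethylidene-transfer ylide: 1,6-addition to the unhindered δ-carbon C5 (the β-carbon C8a is deactivated by O1), then 3-exo-tet closure onto C4a; the new cyclopropane centres are erased in step 8.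

**Step 8**
Reactants: 11 σ-homo-o-quinone monoketal
Product: 12 (2R)-2-ethenyl-7-methoxy-5-methyl-3,4-dihydrocyclohepta[b]pyran-8(2H)-one
Conditions: TFA, CH2Cl2, 0 °C
Reagents that add atoms: none
Why: acid ionises the ketal next to the cyclopropane, the cyclopropylcarbinyl cation opens across the C4a–C5 bond and loses a proton to give the 2-methoxytropone (ring expansion of a σ-homo-o-quinone monoketal); C2 is not involved.

**Step 9**
Reactants: 12 (2R)-2-ethenyl-7-methoxy-5-methyl-3,4-dihydrocyclohepta[b]pyran-8(2H)-one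
Product: 13 (2R)-7-methoxy-5-methyl-2-[(E)-2-(4,4,5,5-tetramethyl-1,3,2-dioxaborolan-2-yl)ethenyl]-3,4-dihydrocyclohepta[b]pyran-8(2H)-one
Conditions: vinyl-Bpin (3 equiv), second-generation Grubbs catalyst RuCl2(=CHPh)(H2IMes)(PCy3) (5 mol %), CH2Cl2, 40 °C
Reagents that add atoms: vinylboronic acid pinacol ester, C=CB1OC(C)(C)C(C)(C)O1
Why: olefin cross-metathesis of the monosubstituted alkene with vinyl-Bpin, which gives the (E)-alkenylboronate under thermodynamic control.

**Step 10**
Reactants: 2 2-hydroxy-5-methoxy-4-(methoxymethoxy)benzaldehyde; 14 (2E)-4-[(tert-butyldimethylsilyl)oxy]but-2-enal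
Product: 15 (2R)-2-{[(tert-butyldimethylsilyl)oxy]methyl}-6-methoxy-7-(methoxymethoxy)-2H-chromene-3-carbaldehyde
Conditions: (R)-α,α-diphenylprolinol trimethylsilyl ether (20 mol %), 2-nitrobenzoic acid (20 mol %), 4 Å MS, toluene, 25 °C
Reagents that add atoms: none
Why: iminium/enamine organocascade (oxa-Michael addition, then intramolecular aldol condensation); the phenol adds to the β-carbon of the iminium ion on the face away from the diphenyl(siloxy)methyl group, which with the (R)-catalyst should give (2R).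

**Step 11**
Reactants: 15 (2R)-2-{[(tert-butyldimethylsilyl)oxy]methyl}-6-methoxy-7-(methoxymethoxy)-2H-chromene-3-carbaldehyde
Product: 17 tert-butyl{[(2R)-6-methoxy-7-(methoxymethoxy)-3-methylidene-3,4-dihydro-2H-chromen-2-yl]methoxy}dimethylsilane, via tosylhydrazone 16 (not isolated)
Conditions: TsNHNH2, MgSO4, CHCl3, 25 °C; then catecholborane, 0 °C; then NaOAc·3H2O, 60 °C
Reagents that add atoms: none
Why: reduction of an α,β-unsaturated tosylhydrazone with 1,3-transposition of the alkene (Kabalka–Hutchins reaction): hydride adds to C=N, sulfinate is lost and the allylic diazene delivers hydrogen to C4 by a retro-ene shift with loss of N2, leaving the exocyclic C3 methylene; C2 is untouched.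

**Step 12**
Reactants: 17 tert-butyl{[(2R)-6-methoxy-7-(methoxymethoxy)-3-methylidene-3,4-dihydro-2H-chromen-2-yl]methoxy}dimethylsilane
Product: 18 [(2R)-6-methoxy-7-(methoxymethoxy)-3-methylidene-3,4-dihydro-2H-chromen-2-yl]methanol
Conditions: TBAF, THF, 0 °C
Reagents that add atoms: none
Why: fluoride-mediated cleavage of the silyl ether; the MOM ether is inert.

**Step 13**
Reactants: 18 [(2R)-6-methoxy-7-(methoxymethoxy)-3-methylidene-3,4-dihydro-2H-chromen-2-yl]methanol
Product: 19 [(2R,3R)-6-methoxy-7-(methoxymethoxy)-3-methyl-3,4-dihydro-2H-chromen-2-yl]methanol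
Conditions: [Ir(cod)(PCy3)(py)]PF6 (5 mol %), H2 (1 atm), CH2Cl2, 25 °C
Reagents that add atoms: none
Why: hydroxyl-directed hydrogenation with Crabtree's catalyst: the homoallylic OH binds iridium and H2 is delivered to the alkene face syn to the CH2OH group, so the new C3 methyl should end up trans to it (3R).

**Step 14**
Reactants: 19 [(2R,3R)-6-methoxy-7-(methoxymethoxy)-3-methyl-3,4-dihydro-2H-chromen-2-yl]methanol
Product: 20 (2R,3R)-6-methoxy-7-(methoxymethoxy)-3-methyl-3,4-dihydro-2H-chromene-2-carbaldehyde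
Conditions: Dess–Martin periodinane, CH2Cl2, 0 °C
Reagents that add atoms: none
Why: Dess–Martin oxidation of the primary alcohol under non-basic conditions; the 2,3-trans aldehyde is also the thermodynamically preferred epimer.

**Step 15**
Reactants: 20 (2R,3R)-6-methoxy-7-(methoxymethoxy)-3-methyl-3,4-dihydro-2H-chromene-2-carbaldehyde
Product: 21 (2R,3R)-2-[(E)-2-iodoethenyl]-6-methoxy-7-(methoxymethoxy)-3-methyl-3,4-dihydro-2H-chromene
Conditions: CrCl2 (6 equiv), CHI3 (2 equiv), THF/1,4-dioxane, 0 to 25 °C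
Reagents that add atoms: iodoform, IC(I)I
Why: Takai olefination (geminal dichromium species from CHI3 and CrCl2), which gives (E)-vinyl iodides from aldehydes and does not enolise the α-aryloxy aldehyde.

**Step 16**
Reactants: 21 (2R,3R)-2-[(E)-2-iodoethenyl]-6-methoxy-7-(methoxymethoxy)-3-methyl-3,4-dihydro-2H-chromene
Product: 23 (2R,3R)-2-[(E)-2-iodoethenyl]-6,6-dimethoxy-3-methyl-3,4-dihydro-2H-chromen-7(6H)-one, via free phenol 22 (not isolated)
Conditions: HCl (cat.), MeOH, 40 °C; then NaHCO3, PhI(OAc)2 (1.1 equiv), MeOH, 0 °C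
Reagents that add atoms: methanol, CO
Why: as in step 6, acetal exchange frees the phenol and hypervalent-iodine oxidative dearomatisation in methanol gives the o-quinone monoketal; the vinyl iodide is inert.

**Step 17**
Reactants: 23 (2R,3R)-2-[(E)-2-iodoethenyl]-6,6-dimethoxy-3-methyl-3,4-dihydro-2H-chromen-7(6H)-one
Product: 24 σ-homo-o-quinone monoketal, i.e. 23 with a CH(CH3) bridge across C4a–C5 (mixture at the three new centres)
Conditions: [PhS(O)(NMe2)Et]BF4 (1.5 equiv), NaH, DMSO, 25 °C
Reagents that add atoms: (dimethylamino)ethylphenyloxosulfonium tetrafluoroborate, CC[S+](=O)(N(C)C)c1ccccc1.F[B-](F)(F)F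
Why: as in step 7, Corey–Chaykovsky-type ethylidene transfer by 1,6-addition at C5 and closure onto C4a; the new centres are erased in step 18.

**Step 18**
Reactants: 24 σ-homo-o-quinone monoketal
Product: 25 (2R,3R)-2-[(E)-2-iodoethenyl]-7-methoxy-3,5-dimethyl-3,4-dihydrocyclohepta[b]pyran-8(2H)-one
Conditions: TFA, CH2Cl2, 0 °C
Reagents that add atoms: none
Why: as in step 8, ketal ionisation, cyclopropylcarbinyl ring opening and proton loss give the 2-methoxytropone; C2 and C3 are not involved.

**Step 19**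
Reactants: 13 (2R)-7-methoxy-5-methyl-2-[(E)-2-(4,4,5,5-tetramethyl-1,3,2-dioxaborolan-2-yl)ethenyl]-3,4-dihydrocyclohepta[b]pyran-8(2H)-one; 25 (2R,3R)-2-[(E)-2-iodoethenyl]-7-methoxy-3,5-dimethyl-3,4-dihydrocyclohepta[b]pyran-8(2H)-one
Product: 26 bis(O-methyl) ether of the target: (2R,3R)-7-methoxy-2-[(1E,3E)-4-[(2R)-7-methoxy-5-methyl-8-oxo-2,3,4,8-tetrahydrocyclohepta[b]pyran-2-yl]buta-1,3-dien-1-yl]-3,5-dimethyl-3,4-dihydrocyclohepta[b]pyran-8(2H)-one
Conditions: PdCl2(dppf) (5 mol %), K3PO4 (aq, 3 equiv), THF, 25 °C, degassed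
Reagents that add atoms: none
Why: Suzuki–Miyaura coupling of alkenyl iodide and alkenylboronate with retention of both alkene geometries gives the (E,E)-diene; oxidative addition to the C–I bond at room temperature should outrun ionisation of the allylic C2–O bonds.

**Step 20**
Reactants: 26 bis(O-methyl) ether of the target
Product: 27 target CNP0332980.1
Conditions: MgI2 (6 equiv), THF/toluene, 50 °C; then aq. NH4Cl
Reagents that add atoms: none
Why: chelation-assisted nucleophilic O-demethylation: magnesium binds the tropone carbonyl and the adjacent methoxy oxygen and iodide attacks the methyl group (SN2), so no bond to a ring carbon or to C2 is broken; the free tropolone equilibrates to the tautomer drawn for the target.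

**Compound list**

1 | 2,4-dihydroxy-5-methoxybenzaldehyde | O=Cc1cc(OC)c(O)cc1O | starting material
2 | 2-hydroxy-5-methoxy-4-(methoxymethoxy)benzaldehyde | O=Cc1cc(OC)c(OCOC)cc1O | intermediate
3 | (Z)-3-iodoprop-2-en-1-ol | OC/C=C\I | starting material
4 | 2-{[(1Z)-3-hydroxyprop-1-en-1-yl]oxy}-5-methoxy-4-(methoxymethoxy)benzaldehyde | O=Cc1cc(OC)c(OCOC)cc1O/C=C\CO | intermediate
5 | (2Z)-3-[2-ethenyl-4-methoxy-5-(methoxymethoxy)phenoxy]prop-2-en-1-ol | C=Cc1cc(OC)c(OCOC)cc1O/C=C\CO | intermediate
6 | 1-{[(1Z)-3-chloroprop-1-en-1-yl]oxy}-2-ethenyl-4-methoxy-5-(methoxymethoxy)benzene | C=Cc1cc(OC)c(OCOC)cc1O/C=C\CCl | intermediate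
7 | 9-{2-[2-{[(1Z)-3-chloroprop-1-en-1-yl]oxy}-5-methoxy-4-(methoxymethoxy)phenyl]ethyl}-9-borabicyclo[3.3.1]nonane | ClC/C=C\Oc1cc(OCOC)c(OC)cc1CCB1C2CCCC1CCC2 | intermediate (not isolated)
8 | (2R)-2-ethenyl-6-methoxy-7-(methoxymethoxy)-3,4-dihydro-2H-chromene | C=C[C@H]1CCc2cc(OC)c(OCOC)cc2O1 | intermediate
9 | (2R)-2-ethenyl-6-methoxy-3,4-dihydro-2H-chromen-7-ol | C=C[C@H]1CCc2cc(OC)c(O)cc2O1 | intermediate (not isolated)
10 | (2R)-2-ethenyl-6,6-dimethoxy-3,4-dihydro-2H-chromen-7(6H)-one | C=C[C@H]1CCC2=CC(OC)(OC)C(=O)C=C2O1 | intermediate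
11 | σ-homo-o-quinone monoketal (CH(CH3) bridge across C4a–C5 of 10; cyclopropane centres unassigned) | C=C[C@H]1CCC23C(C)C2C(OC)(OC)C(=O)C=C3O1 | intermediate
12 | (2R)-2-ethenyl-7-methoxy-5-methyl-3,4-dihydrocyclohepta[b]pyran-8(2H)-one | C=C[C@H]1CCC2=C(C)C=C(OC)C(=O)C=C2O1 | intermediate
13 | (2R)-7-methoxy-5-methyl-2-[(E)-2-(4,4,5,5-tetramethyl-1,3,2-dioxaborolan-2-yl)ethenyl]-3,4-dihydrocyclohepta[b]pyran-8(2H)-one | CC1(C)OB(/C=C/[C@H]2CCC3=C(C)C=C(OC)C(=O)C=C3O2)OC1(C)C | intermediate
14 | (2E)-4-[(tert-butyldimethylsilyl)oxy]but-2-enal | O=C/C=C/CO[Si](C)(C)C(C)(C)C | starting material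
15 | (2R)-2-{[(tert-butyldimethylsilyl)oxy]methyl}-6-methoxy-7-(methoxymethoxy)-2H-chromene-3-carbaldehyde | CC(C)(C)[Si](C)(C)OC[C@@H]1Oc2cc(OCOC)c(OC)cc2C=C1C=O | intermediate
16 | N-tosylhydrazone of 15 | CC(C)(C)[Si](C)(C)OC[C@@H]1Oc2cc(OCOC)c(OC)cc2C=C1/C=N/NS(=O)(=O)c1ccc(C)cc1 | intermediate (not isolated)
17 | tert-butyl{[(2R)-6-methoxy-7-(methoxymethoxy)-3-methylidene-3,4-dihydro-2H-chromen-2-yl]methoxy}dimethylsilane | CC(C)(C)[Si](C)(C)OC[C@@H]1Oc2cc(OCOC)c(OC)cc2CC1=C | intermediate
18 | [(2R)-6-methoxy-7-(methoxymethoxy)-3-methylidene-3,4-dihydro-2H-chromen-2-yl]methanol | OC[C@@H]1Oc2cc(OCOC)c(OC)cc2CC1=C | intermediate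
19 | [(2R,3R)-6-methoxy-7-(methoxymethoxy)-3-methyl-3,4-dihydro-2H-chromen-2-yl]methanol | OC[C@@H]1Oc2cc(OCOC)c(OC)cc2C[C@H]1C | intermediate
20 | (2R,3R)-6-methoxy-7-(methoxymethoxy)-3-methyl-3,4-dihydro-2H-chromene-2-carbaldehyde | O=C[C@@H]1Oc2cc(OCOC)c(OC)cc2C[C@H]1C | intermediate
21 | (2R,3R)-2-[(E)-2-iodoethenyl]-6-methoxy-7-(methoxymethoxy)-3-methyl-3,4-dihydro-2H-chromene | I/C=C/[C@@H]1Oc2cc(OCOC)c(OC)cc2C[C@H]1C | intermediate
22 | (2R,3R)-2-[(E)-2-iodoethenyl]-6-methoxy-3-methyl-3,4-dihydro-2H-chromen-7-ol | I/C=C/[C@@H]1Oc2cc(O)c(OC)cc2C[C@H]1C | intermediate (not isolated)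
23 | (2R,3R)-2-[(E)-2-iodoethenyl]-6,6-dimethoxy-3-methyl-3,4-dihydro-2H-chromen-7(6H)-one | I/C=C/[C@@H]1OC2=CC(=O)C(OC)(OC)C=C2C[C@H]1C | intermediate
24 | σ-homo-o-quinone monoketal (CH(CH3) bridge across C4a–C5 of 23; cyclopropane centres unassigned) | I/C=C/[C@@H]1OC2=CC(=O)C(OC)(OC)C3C(C)C23C[C@H]1C | intermediate
25 | (2R,3R)-2-[(E)-2-iodoethenyl]-7-methoxy-3,5-dimethyl-3,4-dihydrocyclohepta[b]pyran-8(2H)-one | I/C=C/[C@@H]1OC2=CC(=O)C(OC)=CC(C)=C2C[C@H]1C | intermediate
26 | bis(O-methyl) ether of the target | C[C@@H]1CC2=C(C)C=C(OC)C(=O)C=C2O[C@H]1/C=C/C=C/[C@H]1CCC2=C(C)C=C(OC)C(=O)C=C2O1 | intermediate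
27 | CNP0332980.1 | Cc1cc(=O)c(O)cc2c1C[C@@H](C)[C@H](/C=C/C=C/[C@H]1CCc3c(C)cc(=O)c(O)cc3O1)O2 | target

**Step count.** Total: 20 steps. Longest linear sequence: 12 steps (step 1, steps 10–18, steps 19 and 20).

**Steps most likely to fail**

1. Step 5 (key step). The γ-aryloxyallyl chloride may ionise or be attacked by alkoxide before the alkyl group reaches copper, the boron-to-copper transfer may be slow, or the ligand may give poor facial selection in the ring-closing mode. Fallback with known chemistry, which closes ring C at O1–C2 instead: it sets out from 2. Wittig methylenation would give 4-methoxy-5-(methoxymethoxy)-2-vinylphenol F1. Hydroboration with 9-BBN (the phenol is borylated as well) would give the bis-borylated adduct F2, used directly in a B-alkyl Suzuki–Miyaura coupling with vinyl bromide (PdCl2(dppf), K3PO4) to give 2-(but-3-en-1-yl)-4-methoxy-5-(methoxymethoxy)phenol F3. Cross-metathesis with (Z)-but-2-ene-1,4-diyl dimethyl biscarbonate would give methyl (2E)-5-[2-hydroxy-5-methoxy-4-(methoxymethoxy)phenyl]pent-2-en-1-yl carbonate F4. Asymmetric allylic etherification (Pd2(dba)3·CHCl3, Trost DACH-phenyl ligand, AcOH, CH2Cl2) then closes the ring, and the fallback comes back to the route at 8.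

2. Step 7 (the same operation recurs as step 17). The substituted ylide may add at C8a with expulsion of the ring oxygen, add to the carbonyl group, or transfer ethylidene too slowly. Fallback: from 10, 1,3-dipolar cycloaddition of diazoethane (Et2O, 0 °C) across C4a=C5 would give the 1-pyrazoline F5, and photolysis (350 nm) with loss of N2 would return to the route at 11. In the same way 23 would give the 1-pyrazoline F6 and return at 24.

3. Step 20. The Lewis acid may ionise the pentadienylic C2–O1 bonds (epimerisation, ring opening), or the second demethylation may stall. Fallback by changing the order of events so that the ethers are cleaved before the diene exists: from 25, MgI2 would give the free tropolone (2R,3R)-8-hydroxy-2-[(E)-2-iodoethenyl]-3,5-dimethyl-3,4-dihydrocyclohepta[b]pyran-7(2H)-one F7. From 13, MgI2 would give the free tropolone boronate (2R)-8-hydroxy-5-methyl-2-[(E)-2-(4,4,5,5-tetramethyl-1,3,2-dioxaborolan-2-yl)ethenyl]-3,4-dihydrocyclohepta[b]pyran-7(2H)-one F8. Suzuki–Miyaura coupling of F7 and F8 as their potassium tropolonates (PdCl2(dppf), excess K3PO4) would come back to the route at 27.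

**Further compounds**

F1 | step 5 | 4-methoxy-5-(methoxymethoxy)-2-vinylphenol | C=Cc1cc(OC)c(OCOC)cc1O
F2 | step 5 | bis-borylated hydroboration adduct of F1 (not isolated) | COCOc1cc(OB2C3CCCC2CCC3)c(CCB2C3CCCC2CCC3)cc1OC
F3 | step 5 | 2-(but-3-en-1-yl)-4-methoxy-5-(methoxymethoxy)phenol | C=CCCc1cc(OC)c(OCOC)cc1O
F4 | step 5 | methyl (2E)-5-[2-hydroxy-5-methoxy-4-(methoxymethoxy)phenyl]pent-2-en-1-yl carbonate | COC(=O)OC/C=C/CCc1cc(OC)c(OCOC)cc1O
F5 | step 7 | 1-pyrazoline from 10 and diazoethane (fused at C4a–C5) | C=C[C@H]1CCC23N=NC(C)C2C(OC)(OC)C(=O)C=C3O1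
F6 | step 17 | 1-pyrazoline from 23 and diazoethane (fused at C4a–C5) | I/C=C/[C@@H]1OC2=CC(=O)C(OC)(OC)C3C(C)N=NC23C[C@H]1C
F7 | step 20 | (2R,3R)-8-hydroxy-2-[(E)-2-iodoethenyl]-3,5-dimethyl-3,4-dihydrocyclohepta[b]pyran-7(2H)-one | I/C=C/[C@@H]1OC2=CC(O)=C(O)C=C(C)C2=C1 
F8 | step 20 | (2R)-8-hydroxy-5-methyl-2-[(E)-2-(4,4,5,5-tetramethyl-1,3,2-dioxaborolan-2-yl)ethenyl]-3,4-dihydrocyclohepta[b]pyran-7(2H)-one | CC1(C)OB(/C=C/[C@H]2CCc3c(C)cc(=O)c(O)cc3O2)OC1(C)C
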